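## The problem

The target is apigenin (5,7,4'-trihydroxyflavone) carrying at C8 a (2R)-5-methyl-2-(prop-1-en-2-yl)hex-5-en-1-yl chain. Ring A is a hexasubstituted benzene of the phloroglucinol type: O1 at C8a, the chain at C8, OH at C7, H at C6, OH at C5 and the C4 carbonyl at C4a. The chain must sit between O1 and O7 and not at the similar-looking C6. Alkylating a preformed phloroglucinol with a β-branched primary electrophile is a poor reaction and does not tell C6 from C8, and closing ring C on a 2,6-dihydroxyaryl ketone meets the same ambiguity. The single stereocenter lies in the chain, one carbon from the ring and next to an isopropenyl group; nothing in the flat flavone can control it, so it is bought with (R)-limonene, which also supplies ten of the twelve chain carbons. The centre is never enolisable, but it is allylic. Together with the two 1,1-disubstituted alkenes it excludes strong acid (tertiary cations, capture by the C7 hydroxyl to a chroman, double-bond migration), hydrogenation, peracids and electrophilic halogen once the chain is present. Protecting groups must therefore leave under neutral conditions, and a halogen handle has to arrive inside a building block. The key step rests on the sequence C8a(O)–C8(alkyl)–C7(O)–C6(H)–C5(O)–C4a(acyl): C5–C6–C7–C8 is a 1,3-dioxygenated diene with the chain on its terminus, C4a–C8a is an acetylenic ester, and bromine can stand in for the C8a oxygen until ring C is closed.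

## Retrosynthesis

**Target 26 to flavone 25.** The three phenols are unmasked last. Allyl ethers are chosen because zerovalent palladium removes them at room temperature without acid or hydrogen, so the alkenes and the allylic stereocenter are not at risk. Compound 25 is the tri-O-allyl ether of the target.

**Flavone 25 to diketone 24.** The O1–C8a bond is cut. The neighbouring cut, O1–C2 by cyclodehydration of a 2-hydroxyaryl diketone, would require one free hydroxyl next to the chain and a protected one at C5, which is the C6/C8 problem again. With bromine at C8a only one enol oxygen of 24 can reach the ring carbon through a six-membered transition state. The forward step is a copper-catalysed intramolecular O-arylation at a bromide flanked by the chain and the acyl group.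

**Diketone 24 to aldehyde 19 and ketone 21.** The C3–C4 bond is cut as an aldol addition of the lithium enolate 22 of 4'-(allyloxy)acetophenone 21 to aldehyde 19, giving aldol 23, followed by oxidation. A direct Claisen condensation on ester 17 would save three steps, but that ester is flanked by bromine and an ether oxygen and is a poor electrophile, whereas the aldehyde is not. Aldehyde 19 comes from 17 through alcohol 18, 17 from resorcinol 16 by allylation, and 21 from 4'-hydroxyacetophenone 20.

**Bromo-resorcylate 16 to diene 12 and bromoalkyne 14.** C8–C8a and C4a–C5 are cut together, which takes ring A apart into an acyclic 1-ethoxy-1,3-bis(trimethylsilyloxy)diene carrying the whole chain and a three-carbon bromoalkynoate. Against the alternative of cutting the C8–CH2 bond, this fixes the position of every substituent by the polarity of the two partners, with cycloadduct 15 as the only intermediate. The forward reaction must deliver the right regiochemistry, keep bromine on carbon and aromatise without acid.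

**Diene 12 to β-keto ester 9.** Two silylations, through enol ether 10 and dienolate 11, lead back to 9. The bond between the future C6 and C7 is then cut: acid 6, activated as imidazolide 8, acylates the malonate half-ester 7. γ-Alkylation of an acetoacetate dianion would need a β-branched iodide one carbon shorter than anything limonene offers directly, so the acylation is preferred.

**Acid 6 to (R)-limonene 1.** Acid 6 is limonene plus two one-carbon units. Pinnick oxidation leads back to aldehyde 5 and hydrolysis to enol ether 4. Two Wittig disconnections, through keto enol ether 3, lead to keto aldehyde 2, the ozonolysis product of the ring alkene of 1. The aldehyde carbon of 2 becomes C8, the methoxymethylene carbon becomes C7, and C4 of limonene becomes the (R) centre of the target. The descriptor stays R throughout because the ring-side branch always outranks the methallyl-side branch.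

**Bromoalkyne 14 to methyl propiolate 13.** Bromination of the terminal alkyne.

## Roads not taken

**Alternative 1:** Ring C is cut at C3–C4 and O1–C2, giving salicylaldehyde A2 and aroyl sulfoxonium ylide A3. In the forward sense [Cp*RhCl2]2 with AgSbF6 (trivalent rhodium) activates the aldehyde C–H bond of A2, carbene transfer from A3 forms C3–C4, and cyclodehydration forms O1–C2 to give the tri-MOM flavone A1.
- Merits: it is the most convergent plan, needs no halogen, and builds ring C in one step where the chosen route needs five steps from ester 17.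
- Weak points: A2 is the regiodefined C-alkyl phloroglucinol that is the real difficulty, with one particular ortho hydroxyl free. Three MOM ethers must be removed at the end with acid, under which the chain alkenes cyclise onto the C7 hydroxyl. A cationic rhodium/silver system is also less innocent towards the alkenes.
- Comparison: Alternative 1 is better in convergence and endgame length. The chosen plan sets against this a ring A whose pattern is fixed by construction and a deprotection that needs no acid.

**Alternative 2:** Ring A is cut into siloxyalkyne A5 and 3-ethoxycyclobut-2-en-1-one A6. On heating, A6 opens to a vinylketene, which adds to A5; electrocyclic opening, 6π closure and tautomerisation give phenol A4. The alkyne carbons become C8 and C7, and the free hydroxyl is the future O1.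
- Merits: the regiochemistry is dictated by the mechanism, the three oxygens emerge differentiated, and the step is thermal and neutral with good precedent. In regiocontrol it is at least the equal of the chosen plan and it avoids a haloalkyne.
- Weak points: C4a is still C–H, so the C4 carbon must be introduced afterwards by ortho-acylation in competition with C6. The C5 oxygen is an ethyl ether whose cleavage needs boron halides or hot thiolate, which the alkenes or the flavone will not tolerate. A5 needs an ester-to-ynolate homologation on the same limonene-derived chain.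
- Comparison: the chosen plan sets against this the acyl carbon already in place at C4a and two free phenols at the moment ring A forms, so the protecting groups can be chosen for a neutral endgame.

**Alternative 3:** C7–C8 and C5–C6 are cut, leaving pyranone ester A8 with rings C and B preformed. LiN(i-Pr)2 generates the vinylogous enolate of the side-chain methylene, N-acetylimidazole A9 acetylates it on carbon, and a second deprotonation closes the acetyl methyl onto the ring ester to give the 4'-silyl ether A7.
- Merits: O1–C8a exists from the start, so there is no C6/C8 question. The 5,7-diol appears unprotected and only one silyl ether remains for fluoride. In the endgame this road is clearly better than the chosen one.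
- Weak points: A8 needs its own multistep synthesis with a chain one carbon longer. The key step stacks site-selective deprotonation against ring opening of the pyranone, C- versus O-acetylation and a second enolisation in one flask, with precedent only on simpler pyranones.
- Comparison: the chosen plan sets against this reaction classes of broad precedent in separate, checkable steps.

Key step: step 9

Assumption: diene 12 is formed and used as a mixture of double-bond isomers (3Z expected to predominate); this geometry is erased on aromatisation, so it affects rate only.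

## Route

Step 1
Reactants: 1 (R)-(+)-limonene
Product: 2 (3R)-6-oxo-3-(prop-1-en-2-yl)heptanal
Conditions: O3 (1 equiv), CH2Cl2/MeOH, −78 °C; then Me2S, −78 → 20 °C
Reagents that add atoms: ozone, O=[O+][O-]
Why: Alkene ozonolysis; electrophilic ozone attacks the trisubstituted ring alkene faster than the isopropenyl group, and reductive work-up gives the keto aldehyde with the limonene stereocenter untouched.

Step 2
Reactants: 2 (3R)-6-oxo-3-(prop-1-en-2-yl)heptanal
Product: 4 (4R)-1-methoxy-7-methyl-4-(prop-1-en-2-yl)octa-1,7-diene (E/Z mixture), via keto enol ether 3 (not isolated)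
Conditions: Ph3P(CH2OMe)Cl, KN(SiMe3)2, THF, −78 → 0 °C; then Ph3P=CH2 (from Ph3PCH3Br, KN(SiMe3)2), 0 → 20 °C
Reagents that add atoms: (methoxymethyl)triphenylphosphonium chloride, COC[P+](c1ccccc1)(c1ccccc1)c1ccccc1.[Cl-]; methyltriphenylphosphonium bromide, C[P+](c1ccccc1)(c1ccccc1)c1ccccc1.[Br-]
Why: Two Wittig olefinations in sequence; the methoxymethylene ylide is consumed by the aldehyde at low temperature before the methyl ketone reacts, and the ketone is then methylenated by excess Ph3P=CH2. The stereocenter is β to both carbonyl groups and cannot epimerise.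

Step 3
Reactants: 4 (4R)-1-methoxy-7-methyl-4-(prop-1-en-2-yl)octa-1,7-diene
Product: 5 (4R)-7-methyl-4-(prop-1-en-2-yl)oct-7-enal
Conditions: aq. HCl (0.05 M), THF, 20 °C
Reagents that add atoms: water, O
Why: Acid-catalysed enol ether hydrolysis; enol ethers are protonated several orders of magnitude faster than 1,1-dialkylalkenes, so very dilute acid frees the aldehyde without touching the two alkenes.

Step 4
Reactants: 5 (4R)-7-methyl-4-(prop-1-en-2-yl)oct-7-enal
Product: 6 (4R)-7-methyl-4-(prop-1-en-2-yl)oct-7-enoic acid
Conditions: NaClO2, NaH2PO4, 2-methylbut-2-ene (excess), t-BuOH/H2O, 0 → 20 °C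
Reagents that add atoms: sodium chlorite, [Na+].[O-]Cl=O
Why: Pinnick oxidation; the excess of trisubstituted scavenger alkene takes up the hypochlorous acid so that the less nucleophilic chain alkenes are not chlorinated.

Step 5
Reactants: 6 (4R)-7-methyl-4-(prop-1-en-2-yl)oct-7-enoic acid; 7 potassium ethyl malonate (KO2CCH2CO2Et)
Product: 9 ethyl (6R)-9-methyl-3-oxo-6-(prop-1-en-2-yl)dec-9-enoate, via acyl imidazolide 8 (not isolated)
Conditions: CDI, THF, 20 °C; then KO2CCH2CO2Et, MgCl2, THF, 20 → 45 °C
Reagents that add atoms: 1,1'-carbonyldiimidazole, O=C(n1ccnc1)n1ccnc1 (supplies the imidazolyl group of 8; none of its atoms remain in 9)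
Why: Masamune–Brooks chain extension; the magnesium enolate of the malonate half-ester is C-acylated by the imidazolide and decarboxylates to the β-keto ester under near-neutral conditions.

Step 6
Reactants: 9 ethyl (6R)-9-methyl-3-oxo-6-(prop-1-en-2-yl)dec-9-enoate
Product: 10 ethyl (6R)-9-methyl-6-(prop-1-en-2-yl)-3-(trimethylsilyloxy)deca-2,9-dienoate (mainly 2Z)
Conditions: Me3SiCl, Et3N, hexane, 20 °C
Reagents that add atoms: chlorotrimethylsilane, C[Si](C)(C)Cl
Why: O-Silylation of the enolised β-keto ester with Me3SiCl/Et3N is the standard first stage in the preparation of 1-alkoxy-1,3-bis(silyloxy)dienes.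

Step 7
Reactants: 10 ethyl (6R)-9-methyl-6-(prop-1-en-2-yl)-3-(trimethylsilyloxy)deca-2,9-dienoate
Product: 12 (6R)-1-ethoxy-9-methyl-6-(prop-1-en-2-yl)-1,3-bis(trimethylsilyloxy)deca-1,3,9-triene (isomer mixture, used crude), via lithium dienolate 11 (not isolated)
Conditions: LiN(i-Pr)2, THF, −78 °C; then Me3SiCl, −78 → 20 °C
Reagents that add atoms: chlorotrimethylsilane, C[Si](C)(C)Cl
Why: Kinetic γ-deprotonation of the silyloxy enoate gives the extended ester enolate, which is O-silylated to the silyl ketene acetal; the stereocenter is two carbons from the deprotonated position.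

Step 8
Reactants: 13 methyl propiolate
Product: 14 methyl 3-bromoprop-2-ynoate
Conditions: NBS, AgNO3 (cat.), acetone, 20 °C
Reagents that add atoms: N-bromosuccinimide, O=C1CCC(=O)N1Br
Why: Silver-catalysed bromination of a terminal alkyne through the silver acetylide is the standard preparation of 3-bromopropiolates.

Step 9
Reactants: 12 (6R)-1-ethoxy-9-methyl-6-(prop-1-en-2-yl)-1,3-bis(trimethylsilyloxy)deca-1,3,9-triene; 14 methyl 3-bromoprop-2-ynoate
Product: 16 methyl 2-bromo-4,6-dihydroxy-3-[(2R)-5-methyl-2-(prop-1-en-2-yl)hex-5-en-1-yl]benzoate, via cyclohexadiene cycloadduct 15 (not isolated)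
Conditions: PhMe, 0 → 60 °C; then NH4F, MeOH, 20 °C
Reagents that add atoms: none
Why: The electron-rich diene 12 and the electron-poor alkyne 14 combine in a normal-demand, strongly asynchronous [4+2] cycloaddition (in the stepwise limit a Mukaiyama–Michael addition followed by 6-exo-trig closure of the ester-stabilised vinyl anion onto the acetal-derived carbon), forming C8–C8a and C4a–C5 and closing the six-membered carbocyclic ring A in one intermolecular event. The closest known reaction type is the Diels–Alder benzannulation of 1-alkoxy-1,3-bis(silyloxy)dienes with acetylenic esters, together with the use of 3-halopropiolates as dienophiles towards oxygenated dienes. Regiochemistry follows from matching the largest HOMO coefficient, at the chain-bearing terminus of 12, with the largest LUMO coefficient, at the β-carbon of the ynoate, so that chain and bromine become neighbours and the acetal carbon is joined to the ester-bearing carbon. Fluoride then strips the silyl groups of 15, the hemiketal at C5 collapses with loss of ethanol and the dienone tautomerises, so aromatisation needs neither acid nor oxidant. No stereocenter is created that survives: the sp3 centres at C8 and C5 of 15 are erased, and the (R) centre, two atoms from the reacting terminus, takes no part. Beyond regiochemistry the step needs ring closure to be faster than loss of bromide from a Michael-type intermediate; a non-polar solvent, the absence of Lewis acid and the outward-pointing chain of the 3Z diene (free s-cis conformation) favour the concerted path. Bromine thus arrives at C8a, a position meta to both oxygens that electrophilic bromination could not reach and that could not be brominated later without attacking the two alkenes.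

Step 10
Reactants: 16 methyl 2-bromo-4,6-dihydroxy-3-[(2R)-5-methyl-2-(prop-1-en-2-yl)hex-5-en-1-yl]benzoate
Product: 17 methyl 2-bromo-3-[(2R)-5-methyl-2-(prop-1-en-2-yl)hex-5-en-1-yl]-4,6-bis(prop-2-en-1-yloxy)benzoate
Conditions: allyl bromide, K2CO3, DMF, 50 °C
Reagents that add atoms: allyl bromide, C=CCBr
Why: Williamson etherification; K2CO3 in DMF alkylates both phenols, including the hydrogen-bonded one ortho to the ester, and the ester withdraws enough electron density to keep alkylation on oxygen.

Step 11
Reactants: 17 methyl 2-bromo-3-[(2R)-5-methyl-2-(prop-1-en-2-yl)hex-5-en-1-yl]-4,6-bis(prop-2-en-1-yloxy)benzoate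
Product: 18 {2-bromo-3-[(2R)-5-methyl-2-(prop-1-en-2-yl)hex-5-en-1-yl]-4,6-bis(prop-2-en-1-yloxy)phenyl}methanol
Conditions: i-Bu2AlH, CH2Cl2, −78 → 0 °C
Reagents that add atoms: none
Why: Hydride reduction of the hindered aryl ester to the benzylic alcohol; aryl bromide, allyl ethers and alkenes are inert to i-Bu2AlH at this temperature.

Step 12
Reactants: 18 {2-bromo-3-[(2R)-5-methyl-2-(prop-1-en-2-yl)hex-5-en-1-yl]-4,6-bis(prop-2-en-1-yloxy)phenyl}methanol
Product: 19 2-bromo-3-[(2R)-5-methyl-2-(prop-1-en-2-yl)hex-5-en-1-yl]-4,6-bis(prop-2-en-1-yloxy)benzaldehyde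
Conditions: MnO2, CH2Cl2, 20 °C
Reagents that add atoms: none
Why: MnO2 oxidises benzylic alcohols selectively to aldehydes without over-oxidation and leaves alkenes alone.

Step 13
Reactants: 20 4'-hydroxyacetophenone
Product: 21 1-[4-(prop-2-en-1-yloxy)phenyl]ethan-1-one
Conditions: allyl bromide, K2CO3, acetone, reflux
Reagents that add atoms: allyl bromide, C=CCBr
Why: Williamson etherification of an acidic phenol; the ring B oxygen receives the same protecting group as ring A so that one final operation removes all three.

Step 14
Reactants: 19 2-bromo-3-[(2R)-5-methyl-2-(prop-1-en-2-yl)hex-5-en-1-yl]-4,6-bis(prop-2-en-1-yloxy)benzaldehyde; 21 1-[4-(prop-2-en-1-yloxy)phenyl]ethan-1-one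
Product: 23 3-{2-bromo-3-[(2R)-5-methyl-2-(prop-1-en-2-yl)hex-5-en-1-yl]-4,6-bis(prop-2-en-1-yloxy)phenyl}-3-hydroxy-1-[4-(prop-2-en-1-yloxy)phenyl]propan-1-one (both carbinol epimers), via lithium enolate 22 (not isolated)
Conditions: 21, LiN(i-Pr)2, THF, −78 °C; then 19, −78 °C; aq. NH4Cl
Reagents that add atoms: none
Why: Directed aldol addition of a preformed lithium enolate to a non-enolisable aldehyde forms the C3–C4 bond; the carbinol centre is formed without control and is erased in step 15.

Step 15
Reactants: 23 aldol adduct
Product: 24 1-{2-bromo-3-[(2R)-5-methyl-2-(prop-1-en-2-yl)hex-5-en-1-yl]-4,6-bis(prop-2-en-1-yloxy)phenyl}-3-[4-(prop-2-en-1-yloxy)phenyl]propane-1,3-dione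
Conditions: Dess–Martin periodinane, CH2Cl2, 0 → 20 °C
Reagents that add atoms: none
Why: Dess–Martin oxidation converts β-hydroxy ketones into 1,3-diketones under neutral conditions and does not react with isolated alkenes or allyl ethers.

Step 16
Reactants: 24 1,3-diketone
Product: 25 8-[(2R)-5-methyl-2-(prop-1-en-2-yl)hex-5-en-1-yl]-5,7-bis(prop-2-en-1-yloxy)-2-[4-(prop-2-en-1-yloxy)phenyl]-4H-chromen-4-one
Conditions: CuI (10 mol %), 1,10-phenanthroline (20 mol %), K2CO3, DMF, 90 °C
Reagents that add atoms: none
Why: Ullmann-type intramolecular O-arylation of a 1-(2-bromoaryl)-1,3-diketone, a known flavone synthesis: under monovalent copper catalysis the enolate oxygen on the carbon bearing ring B displaces bromide at C8a, forming O1–C8a and closing ring C, and it is the only nucleophilic atom that can reach C8a through a six-membered transition state. Copper is used because zerovalent palladium would ionise the aryl allyl ethers.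

Step 17
Reactants: 25 tri-O-allyl flavone
Product: 26 5,7-dihydroxy-2-(4-hydroxyphenyl)-8-[(2R)-5-methyl-2-(prop-1-en-2-yl)hex-5-en-1-yl]-4H-chromen-4-one
Conditions: Pd(PPh3)4 (10 mol %), morpholine (excess), THF, 20 °C
Reagents that add atoms: none
Why: Tsuji–Trost deallylation; zerovalent palladium ionises the three aryl allyl ethers and morpholine traps the π-allyl complexes, so the phenols are released at room temperature without acid and the alkenes and stereocenter stay intact.

## Compound list

1 | (R)-(+)-limonene | CC1=CC[C@@H](CC1)C(C)=C | starting material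
2 | (3R)-6-oxo-3-(prop-1-en-2-yl)heptanal | CC(=O)CC[C@H](CC=O)C(C)=C | intermediate
3 | (5R)-8-methoxy-5-(prop-1-en-2-yl)oct-7-en-2-one (E/Z mixture, not isolated) | CC(=O)CC[C@H](CC=COC)C(C)=C | intermediate
4 | (4R)-1-methoxy-7-methyl-4-(prop-1-en-2-yl)octa-1,7-diene (E/Z mixture) | C=C(C)CC[C@H](CC=COC)C(=C)C | intermediate
5 | (4R)-7-methyl-4-(prop-1-en-2-yl)oct-7-enal | C=C(C)CC[C@H](CCC=O)C(=C)C | intermediate
6 | (4R)-7-methyl-4-(prop-1-en-2-yl)oct-7-enoic acid | C=C(C)CC[C@H](CCC(=O)O)C(=C)C | intermediate
7 | potassium ethyl malonate | CCOC(=O)CC(=O)[O-].[K+] | starting material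
8 | (4R)-1-(1H-imidazol-1-yl)-7-methyl-4-(prop-1-en-2-yl)oct-7-en-1-one (not isolated) | C=C(C)CC[C@H](CCC(=O)n1ccnc1)C(=C)C | intermediate
9 | ethyl (6R)-9-methyl-3-oxo-6-(prop-1-en-2-yl)dec-9-enoate | C=C(C)CC[C@H](CCC(=O)CC(=O)OCC)C(=C)C | intermediate
10 | ethyl (6R)-9-methyl-6-(prop-1-en-2-yl)-3-(trimethylsilyloxy)deca-2,9-dienoate (mainly 2Z) | C=C(C)CC[C@H](CCC(O[Si](C)(C)C)=CC(=O)OCC)C(=C)C | intermediate
11 | lithium dienolate of 10 (not isolated) | C=C(C)CC[C@H](CC=C(O[Si](C)(C)C)C=C(OCC)[O-])C(=C)C.[Li+] | intermediate
12 | (6R)-1-ethoxy-9-methyl-6-(prop-1-en-2-yl)-1,3-bis(trimethylsilyloxy)deca-1,3,9-triene (isomer mixture, 3Z expected to predominate) | C=C(C)CC[C@H](CC=C(O[Si](C)(C)C)C=C(OCC)O[Si](C)(C)C)C(=C)C | intermediate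
13 | methyl propiolate | C#CC(=O)OC | starting material
14 | methyl 3-bromoprop-2-ynoate | COC(=O)C#CBr | intermediate
15 | methyl 2-bromo-6-ethoxy-3-[(2R)-5-methyl-2-(prop-1-en-2-yl)hex-5-en-1-yl]-4,6-bis(trimethylsilyloxy)cyclohexa-1,4-diene-1-carboxylate (diastereomer mixture at the two ring sp3 carbons, not isolated) | C=C(C)CC[C@H](CC1C(Br)=C(C(=O)OC)C(OCC)(O[Si](C)(C)C)C=C1O[Si](C)(C)C)C(=C)C | intermediate
16 | methyl 2-bromo-4,6-dihydroxy-3-[(2R)-5-methyl-2-(prop-1-en-2-yl)hex-5-en-1-yl]benzoate | C=C(C)CC[C@H](Cc1c(O)cc(O)c(C(=O)OC)c1Br)C(=C)C | intermediate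
17 | methyl 2-bromo-3-[(2R)-5-methyl-2-(prop-1-en-2-yl)hex-5-en-1-yl]-4,6-bis(prop-2-en-1-yloxy)benzoate | C=C(C)CC[C@H](Cc1c(OCC=C)cc(OCC=C)c(C(=O)OC)c1Br)C(=C)C | intermediate
18 | {2-bromo-3-[(2R)-5-methyl-2-(prop-1-en-2-yl)hex-5-en-1-yl]-4,6-bis(prop-2-en-1-yloxy)phenyl}methanol | C=C(C)CC[C@H](Cc1c(OCC=C)cc(OCC=C)c(CO)c1Br)C(=C)C | intermediate
19 | 2-bromo-3-[(2R)-5-methyl-2-(prop-1-en-2-yl)hex-5-en-1-yl]-4,6-bis(prop-2-en-1-yloxy)benzaldehyde | C=C(C)CC[C@H](Cc1c(OCC=C)cc(OCC=C)c(C=O)c1Br)C(=C)C | intermediate
20 | 4'-hydroxyacetophenone | CC(=O)c1ccc(O)cc1 | starting material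
21 | 1-[4-(prop-2-en-1-yloxy)phenyl]ethan-1-one | CC(=O)c1ccc(OCC=C)cc1 | intermediate
22 | lithium enolate of 21 (not isolated) | C=C([O-])c1ccc(OCC=C)cc1.[Li+] | intermediate
23 | 3-{2-bromo-3-[(2R)-5-methyl-2-(prop-1-en-2-yl)hex-5-en-1-yl]-4,6-bis(prop-2-en-1-yloxy)phenyl}-3-hydroxy-1-[4-(prop-2-en-1-yloxy)phenyl]propan-1-one (both carbinol epimers) | C=C(C)CC[C@H](Cc1c(OCC=C)cc(OCC=C)c(C(O)CC(=O)c2ccc(OCC=C)cc2)c1Br)C(=C)C | intermediate
24 | 1-{2-bromo-3-[(2R)-5-methyl-2-(prop-1-en-2-yl)hex-5-en-1-yl]-4,6-bis(prop-2-en-1-yloxy)phenyl}-3-[4-(prop-2-en-1-yloxy)phenyl]propane-1,3-dione | C=C(C)CC[C@H](Cc1c(OCC=C)cc(OCC=C)c(C(=O)CC(=O)c2ccc(OCC=C)cc2)c1Br)C(=C)C | intermediate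
25 | 8-[(2R)-5-methyl-2-(prop-1-en-2-yl)hex-5-en-1-yl]-5,7-bis(prop-2-en-1-yloxy)-2-[4-(prop-2-en-1-yloxy)phenyl]-4H-chromen-4-one | C=C(C)CC[C@H](Cc1c(OCC=C)cc(OCC=C)c2c(=O)cc(-c3ccc(OCC=C)cc3)oc12)C(=C)C | intermediate
26 | 5,7-dihydroxy-2-(4-hydroxyphenyl)-8-[(2R)-5-methyl-2-(prop-1-en-2-yl)hex-5-en-1-yl]-4H-chromen-4-one | C=C(C)CC[C@H](Cc1c(O)cc(O)c2c(=O)cc(-c3ccc(O)cc3)oc12)C(=C)C | target

## Step count and least certain steps

Total: 17 steps. Longest linear sequence: 15 steps from (R)-limonene (steps 1–7, 9–12, 14–17); steps 8 and 13 prepare the two side components.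

**Step 9 (key step).** The nucleophilic diene terminus may add to the bromine-bearing carbon and then lose bromide (net alkynylation), or bromine may be transferred to the diene, before the second C–C bond closes. Steric retardation at the substituted terminus would favour these paths and the thermal decomposition of 14. Fallback: the halogen is taken out of the cycloaddition. Methyl propiolate 13 is stannylated (Bu3SnOMe, neat, 20 °C) to methyl 3-(tributylstannyl)prop-2-ynoate F1, whose tin substituent cannot leave in a conjugate addition. Cycloaddition of F1 with 12 in toluene, then NH4F/MeOH, should give, through the stannylated cycloadduct F2, the aryl stannane methyl 4,6-dihydroxy-3-[(2R)-5-methyl-2-(prop-1-en-2-yl)hex-5-en-1-yl]-2-(tributylstannyl)benzoate F3. Allylation as in step 10 gives the bis-allyl ether F4, and ipso-bromodestannylation with N-bromosuccinimide (CH2Cl2, −20 → 0 °C, dark) gives 17, where the route is rejoined.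

**Step 14.** Addition of the ketone enolate to the di-ortho-substituted aldehyde may be slow and reversible, so that retro-aldol cleavage on warming or work-up returns the components. Fallback: a smaller nucleophile that adds irreversibly. 1-Ethynyl-4-(prop-2-en-1-yloxy)benzene F5 (from commercial 4-(allyloxy)benzaldehyde by Ohira–Bestmann homologation) is lithiated with n-BuLi and added to 19 to give the propargylic alcohol F6. MnO2 oxidises it to the ynone F7, conjugate addition of diethylamine gives the enaminone F8, and mild hydrolysis (aq. oxalic acid, THF, 0–20 °C) gives diketone 24.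

**Step 2.** The first ylide may also olefinate the methyl ketone, or the second may not go to completion, leaving mixtures that are hard to separate at this volatile, non-polar stage. Fallback: the two ends are told apart by alkene substitution instead of carbonyl reactivity. Both carbonyl groups of 2 are methylenated with excess Ph3P=CH2 to give (4R)-7-methyl-4-(prop-1-en-2-yl)octa-1,7-diene F9. The hindered bis(3-methylbutan-2-yl)borane hydroborates the monosubstituted alkene faster than the two 1,1-disubstituted ones, and NaBO3 oxidation gives (4R)-7-methyl-4-(prop-1-en-2-yl)oct-7-en-1-ol F10. Dess–Martin oxidation gives aldehyde 5.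

**Step 1.** Over-ozonolysis at the isopropenyl group lowers the yield and gives polar by-products. Fallback: peracid epoxidation, which is more selective for the trisubstituted alkene, converts 1 into (4R)-limonene 1,2-oxide F11 (m-chloroperbenzoic acid, CH2Cl2, 0 °C). Periodic acid (H5IO6, THF/H2O) opens and cleaves the epoxide to keto aldehyde 2.

## Further compounds

F1 | step 9 | methyl 3-(tributylstannyl)prop-2-ynoate | CCCC[Sn](CCCC)(CCCC)C#CC(=O)OC
F2 | step 9 | methyl 6-ethoxy-3-[(2R)-5-methyl-2-(prop-1-en-2-yl)hex-5-en-1-yl]-2-(tributylstannyl)-4,6-bis(trimethylsilyloxy)cyclohexa-1,4-diene-1-carboxylate (not isolated) | C=C(C)CC[C@H](CC1C([Sn](CCCC)(CCCC)CCCC)=C(C(=O)OC)C(OCC)(O[Si](C)(C)C)C=C1O[Si](C)(C)C)C(=C)C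
F3 | step 9 | methyl 4,6-dihydroxy-3-[(2R)-5-methyl-2-(prop-1-en-2-yl)hex-5-en-1-yl]-2-(tributylstannyl)benzoate | C=C(C)CC[C@H](Cc1c(O)cc(O)c(C(=O)OC)c1[Sn](CCCC)(CCCC)CCCC)C(=C)C
F4 | step 9 | methyl 3-[(2R)-5-methyl-2-(prop-1-en-2-yl)hex-5-en-1-yl]-4,6-bis(prop-2-en-1-yloxy)-2-(tributylstannyl)benzoate | C=C(C)CC[C@H](Cc1c(OCC=C)cc(OCC=C)c(C(=O)OC)c1[Sn](CCCC)(CCCC)CCCC)C(=C)C
F5 | step 14 | 1-ethynyl-4-(prop-2-en-1-yloxy)benzene | C#Cc1ccc(OCC=C)cc1
F6 | step 14 | 1-{2-bromo-3-[(2R)-5-methyl-2-(prop-1-en-2-yl)hex-5-en-1-yl]-4,6-bis(prop-2-en-1-yloxy)phenyl}-3-[4-(prop-2-en-1-yloxy)phenyl]prop-2-yn-1-ol | C=C(C)CC[C@H](Cc1c(OCC=C)cc(OCC=C)c(C(O)C#Cc2ccc(OCC=C)cc2)c1Br)C(=C)C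
F7 | step 14 | 1-{2-bromo-3-[(2R)-5-methyl-2-(prop-1-en-2-yl)hex-5-en-1-yl]-4,6-bis(prop-2-en-1-yloxy)phenyl}-3-[4-(prop-2-en-1-yloxy)phenyl]prop-2-yn-1-one | C=C(C)CC[C@H](Cc1c(OCC=C)cc(OCC=C)c(C(=O)C#Cc2ccc(OCC=C)cc2)c1Br)C(=C)C
F8 | step 14 | 1-{2-bromo-3-[(2R)-5-methyl-2-(prop-1-en-2-yl)hex-5-en-1-yl]-4,6-bis(prop-2-en-1-yloxy)phenyl}-3-(diethylamino)-3-[4-(prop-2-en-1-yloxy)phenyl]prop-2-en-1-one | C=C(C)CC[C@H](Cc1c(OCC=C)cc(OCC=C)c(C(=O)C=C(N(CC)CC)c2ccc(OCC=C)cc2)c1Br)C(=C)C
F9 | step 2 | (4R)-7-methyl-4-(prop-1-en-2-yl)octa-1,7-diene | C=C(C)CC[C@H](CC=C)C(=C)C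
F10 | step 2 | (4R)-7-methyl-4-(prop-1-en-2-yl)oct-7-en-1-ol | C=C(C)CC[C@H](CCCO)C(=C)C
F11 | step 1 | (4R)-1-methyl-4-(prop-1-en-2-yl)-7-oxabicyclo[4.1.0]heptane (limonene 1,2-oxide, cis/trans mixture) | CC12OC1C[C@@H](CC2)C(C)=C
A1 | alternative 1 | 5,7-bis(methoxymethoxy)-2-[4-(methoxymethoxy)phenyl]-8-[(2R)-5-methyl-2-(prop-1-en-2-yl)hex-5-en-1-yl]-4H-chromen-4-one | C=C(C)CC[C@H](Cc1c(OCOC)cc(OCOC)c2c(=O)cc(-c3ccc(OCOC)cc3)oc12)C(=C)C
A2 | alternative 1 | 2-hydroxy-4,6-bis(methoxymethoxy)-3-[(2R)-5-methyl-2-(prop-1-en-2-yl)hex-5-en-1-yl]benzaldehyde | C=C(C)CC[C@H](Cc1c(OCOC)cc(OCOC)c(C=O)c1O)C(=C)C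
A3 | alternative 1 | dimethylsulfoxonium 2-[4-(methoxymethoxy)phenyl]-2-oxoethylide | COCOc1ccc(cc1)C(=O)C=S(C)(C)=O
A4 | alternative 2 | 5-ethoxy-2-[(2R)-5-methyl-2-(prop-1-en-2-yl)hex-5-en-1-yl]-3-(triisopropylsilyloxy)phenol | C=C(C)CC[C@H](Cc1c(O)cc(OCC)cc1O[Si](C(C)C)(C(C)C)C(C)C)C(=C)C
A5 | alternative 2 | triisopropyl{[(4R)-7-methyl-4-(prop-1-en-2-yl)oct-7-en-1-yn-1-yl]oxy}silane | C=C(C)CC[C@H](CC#CO[Si](C(C)C)(C(C)C)C(C)C)C(=C)C
A6 | alternative 2 | 3-ethoxycyclobut-2-en-1-one | CCOC1=CC(=O)C1
A7 | alternative 3 | 2-{4-[(tert-butyldimethylsilyl)oxy]phenyl}-5,7-dihydroxy-8-[(2R)-5-methyl-2-(prop-1-en-2-yl)hex-5-en-1-yl]-4H-chromen-4-one | C=C(C)CC[C@H](Cc1c(O)cc(O)c2c(=O)cc(-c3ccc(O[Si](C)(C)C(C)(C)C)cc3)oc12)C(=C)C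
A8 | alternative 3 | methyl 6-{4-[(tert-butyldimethylsilyl)oxy]phenyl}-2-[(3R)-6-methyl-3-(prop-1-en-2-yl)hept-6-en-1-yl]-4-oxo-4H-pyran-3-carboxylate | C=C(C)CC[C@H](CCc1oc(-c2ccc(O[Si](C)(C)C(C)(C)C)cc2)cc(=O)c1C(=O)OC)C(=C)C
A9 | alternative 3 | N-acetylimidazole | CC(=O)n1ccnc1
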